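The pitfall here is to treat this flask as a single time constant, one percent-against-time curve for any charge. At 20.0 min, Wednesday's run reads 56.8% but Saturday's reads 36.2%.

| flask | substrate | remark | time |
|---|---|---|---|
| Wednesday's | 0.19 M | run made earlier |  |
| Thursday's | 0.43 M | run made earlier |  |
| Saturday's | 1.6 M | run made earlier |  |
| blue | 0.20 M |  | 40 min |
| ochre | 0.15 M |  | 40 min |
| violet | 1.5 M |  | 40 min |
| grey | 1.2 M |  | 40 min |
| red | 0.60 M |  | 40 min |
| amber | 0.41 M |  | 40 min |

- Wednesday's (time / min: target / %): 4.00: 18.3; 8.00: 30.1; 12.0: 41.2; 15.0: 49.4; 20.0: 56.8
- Thursday's (time / min: target / %): 2.00: 8.8; 5.00: 18.8; 10.0: 35.9; 15.0: 43.0; 20.0: 50.1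
- Saturday's (time / min: target / %): 1.50: 5.3; 3.00: 11.9; 6.00: 19.5; 10.0: 27.5; 20.0: 36.2

(readings scatter by 1 percentage point)

- all flasks from highest to lowest amount of target, in percent of the substrate charged, at 40 min (blue / ochre / violet / grey / red / amber)
- the amount of target, in percent of the substrate charged of the flask you put first, at 40 min
- the amount of target, in percent of the substrate charged of the flask you put last, at 40 min

My decision is whether the next run should charge ochre rather than blue. I picture a tank with a linear outlet and a second leak that grows with the square of the level. Let a be the fraction of the charge still substrate, and count the linear outflow as target: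

da/dt = −k(a + βa·a), so target fraction y = ln(1 + βu)/β, with u = 1 − exp(−kt).

Here β = g × charge, where g is the self-loss per molar: the start ratio of the squared leak to the linear outlet, for each molar charged.

Wednesday's first reading, where the leak is small, gives k = 0.0505 min⁻¹, a time constant of 19.8 min. For Saturday's last reading, u = 0.636. A first guess comes from the short form y ≈ u/(1 + βu/2):

β = 2.38

Putting that back into the logarithm once:

β = 2.55, so g = 1.59 M⁻¹

The asked time is twice the time constant, so u = 0.867. I then reckon:

ochre 78.8%, blue 76.6%, violet 47.0%

At fixed u, y falls as β rises, so my order follows the charges upward from ochre to violet. Ochre gains 2.2 percentage points on blue, against a scatter of 1 point, which is small but worth one run, so I charge ochre. My curve stands 2.7 points above Thursday's last reading, so I take these figures as high.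

The forecast gives ochre > blue > amber > red > grey > violet, with 73% and 43%, both lower than mine, its figures being “shaded slightly downward”.

The flask gives ochre > blue > amber > red > grey > violet, with ochre at 73.7% and violet at 44.7%.

    substrate → side product (k = 9.30 × 10⁻⁵ s⁻¹)
    substrate → target (k = 8.50 × 10⁻⁴ s⁻¹)
    2 substrate → self-condensation product (k = 6.90 × 10⁻⁴ M⁻¹ s⁻¹)

Ochre reaches 0.935 of my figure and violet 0.951, so g survives and one factor remains. The main reason that violet stands so low is the step from 2 substrate to self-condensation product: without that step violet reads 80.8% against 44.7%. Part of what ochre lacks is side product: without that step ochre reads 78.9%. Side product stands to target at 0.109 in ochre and 0.109 in violet, a steady selectivity. For a neighbour of violet charged with 0.38 M, g and that factor give 65.2%, and the flask reads 65.5%.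

The data were computed from invented constants; scatter was added.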